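**Plan**

- Retrosynthesis: the lactone ring is cut at O2–C3 (enol lactone) and C3–C4 (acylation of the C4 carbanion by a hexanoyl unit), which leaves a ring A o-toluate. Ring A is then cut at C4a–C8a, C5–C6, C6–C7 and C8–C8a into an α-diazo β-keto ester and the ethynyl ether of the ring B phenol. The O–C(sp) bond of that ether leads back to a phenol made from olivetol.
- Forward: ring B is elaborated first (formylation, methylation, benzylation, Baeyer–Villiger). Its hindered oxygen enters the key step as an ynol ether, ring A is built on that oxygen by benzannulation, and the pyranone ring is closed last.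
- Enabling feature: in ring A (C4a, C5–H, C6–OH, C7–H, C8–OAr, C8a–C1) the C6 hydroxyl and the C8 aryloxy group sit 1,3 across C7–H, and C8a carries the C1 carboxyl. A ketene carbon can therefore become C6 and the two carbons of an aryloxyacetylene can become C7 and C8.
- The ketene precursor is taken as its tert-butyl ester: tert-butyl diazoacetate is commercial, the bulky ester resists self-condensation during lateral lithiation, and it is cleaved by acid regardless of its two ortho substituents.
- Stereochemistry: the target has no stereocentre; the only stereogenic atoms on the way (a carbinol and a cyclobutenone carbon) are transient and racemic.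

Key step: step 8

Remark: the di-ortho-substituted aryl ethynyl ether 13 is assumed to survive for some hours in dilute solution at room temperature, since it lacks the β-hydrogen retro-ene path of alkyl ynol ethers.

**Route**

Step 1
Reactants: 1 olivetol (5-pentylbenzene-1,3-diol)
Product: 3 2,4-dihydroxy-6-pentylbenzaldehyde, via iminium chloride 2 (not isolated)
Conditions: POCl3, DMF, 0 °C to rt; then H2O, 50 °C
Reagents that add atoms: N,N-dimethylformamide (CN(C)C=O); water (O)
Why: Vilsmeier–Haack formylation of a 5-alkylresorcinol should occur mainly at the ring position para to one hydroxyl and ortho to the other, the position between the two hydroxyls being the more hindered, as is known for orcinol.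

Step 2
Reactants: 3 2,4-dihydroxy-6-pentylbenzaldehyde
Product: 4 2-hydroxy-4-methoxy-6-pentylbenzaldehyde
Conditions: MeI (1.05 equiv), K2CO3 (1.1 equiv), acetone, rt
Reagents that add atoms: iodomethane (CI)
Why: The 2-hydroxyl is tied up in a hydrogen bond to the formyl oxygen, so Williamson methylation should take place at the free and more acidic 4-hydroxyl.

Step 3
Reactants: 4 2-hydroxy-4-methoxy-6-pentylbenzaldehyde
Product: 5 2-(benzyloxy)-4-methoxy-6-pentylbenzaldehyde
Conditions: BnBr, K2CO3, DMF, 60 °C
Reagents that add atoms: benzyl bromide (BrCc1ccccc1)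
Why: Williamson benzylation of the remaining chelated phenol proceeds under slightly more forcing conditions and installs the protecting group that later masks O2' of ring B.

Step 4
Reactants: 5 2-(benzyloxy)-4-methoxy-6-pentylbenzaldehyde
Product: 7 2-(benzyloxy)-4-methoxy-6-pentylphenol, via aryl formate 6 (not isolated)
Conditions: mCPBA, CH2Cl2, 0 °C to rt; then Et3N, MeOH, rt
Reagents that add atoms: 3-chloroperbenzoic acid (OOC(=O)c1cccc(Cl)c1)
Why: In the Baeyer–Villiger (Dakin-type) oxidation of an ortho/para-dialkoxybenzaldehyde the electron-rich aryl group migrates, and methanolysis of the resulting formate frees the phenol with the 1,2,4-trioxygenation pattern of ring B.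

Step 5
Reactants: 7 2-(benzyloxy)-4-methoxy-6-pentylphenol; 8 trichloroethylene
Product: 10 1-(benzyloxy)-2-{[(E)-1,2-dichloroethenyl]oxy}-5-methoxy-3-pentylbenzene, via dichloroacetylene 9 (not isolated)
Conditions: K2CO3, DMF, 70 °C
Reagents that add atoms: none
Why: Base converts trichloroethylene into dichloroacetylene, to which the phenoxide adds in anti fashion to give the (E)-1,2-dichlorovinyl aryl ether, the established entry to ynol ethers from hydroxyl compounds.

Step 6
Reactants: 10 1-(benzyloxy)-2-{[(E)-1,2-dichloroethenyl]oxy}-5-methoxy-3-pentylbenzene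
Product: 13 1-(benzyloxy)-2-(ethynyloxy)-5-methoxy-3-pentylbenzene, via chloroethynyl ether 11 (not isolated), via lithium acetylide 12 (not isolated)
Conditions: n-BuLi (2.3 equiv), Et2O, −78 to −40 °C; then H2O, −78 °C
Reagents that add atoms: none
Why: Two equivalents of n-BuLi effect β-elimination of HCl to the chloroalkyne and then chlorine–lithium exchange to the acetylide (the standard dichlorovinyl ether route to ynol ethers), and cold protonation should give the terminal ynol ether, which is kept in cold solution and used at once.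

Step 7
Reactants: 14 tert-butyl diazoacetate; 15 methacrolein
Product: 17 tert-butyl 2-diazo-4-methyl-3-oxopent-4-enoate, via hydroxy diazo ester 16 (not isolated)
Conditions: DBU (0.1 equiv), DMSO, rt; then IBX (1.5 equiv), rt
Reagents that add atoms: none
Why: DBU-catalysed aldol-type addition of the diazoacetate C–H to the aldehyde followed by IBX oxidation of the allylic carbinol in the same pot is a known route to vinyl diazo keto esters; it avoids the polymerisation-prone 3-oxopent-4-enoate, and the carbinol stereocentre of racemic 16 is erased.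

Step 8
Reactants: 13 1-(benzyloxy)-2-(ethynyloxy)-5-methoxy-3-pentylbenzene; 17 tert-butyl 2-diazo-4-methyl-3-oxopent-4-enoate
Product: 22 tert-butyl 2-[2-(benzyloxy)-4-methoxy-6-pentylphenoxy]-4-hydroxy-6-methylbenzoate, via vinylketene 18 (not isolated), via cyclobutenone 19 (not isolated), via dienylketene 20 (not isolated), via cyclohexadienone 21 (not isolated)
Conditions: hν (300 nm), ClCH2CH2Cl, rt, 17 (1.3 equiv) added in portions; then 80 °C
Reagents that add atoms: none
Why: Proposed new method: irradiation triggers a Wolff rearrangement of 17 in which the isopropenyl group shifts from the ketone carbon to the diazo carbon (forming C4a–C8a) and leaves ester-substituted vinylketene 18, whose electrophilic ketene carbon is attacked by the unsubstituted, nucleophilic carbon of ynol ether 13 in a (2+2) cycloaddition that forms C6–C7 and C8–C8a in cyclobutenone 19. On warming, 19 opens by a four-electron electrocyclic reaction to dienylketene 20, and ring A is closed by six-electron electrocyclisation of 20 (ketene carbon C6 onto the isopropenyl CH2, C5) to dienone 21, which tautomerises to phenol 22. The closest known reaction type is the Danheiser benzannulation of vinylketenes from unsaturated α-diazo ketones with alkoxy- or siloxyacetylenes; untested here are a 2-diazo-3-oxo ester as ketene source and an aryl ethynyl ether as partner. No stereocentre survives, since the quaternary carbon of racemic 19 becomes aromatic, and the ring opening of 19 is reversible, so only the rotamer with the isopropenyl group cis to the ketene leads on. Regioselectivity is needed and is secured by the polarisation of the ynol ether, which places the aryloxy carbon next to the ester-bearing carbon. Chemoselectivity for (2+2) over hetero (4+2) addition through the ester carbonyl is needed as well, and is favoured because an alkoxycarbonyl oxygen is a much weaker heterodiene terminus than a ketone oxygen and because the ketene is generated at room temperature in the presence of the alkyne.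

Step 9
Reactants: 22 tert-butyl 2-[2-(benzyloxy)-4-methoxy-6-pentylphenoxy]-4-hydroxy-6-methylbenzoate
Product: 23 tert-butyl 4-(benzyloxy)-2-[2-(benzyloxy)-4-methoxy-6-pentylphenoxy]-6-methylbenzoate
Conditions: BnBr, K2CO3, DMF, rt
Reagents that add atoms: benzyl bromide (BrCc1ccccc1)
Why: Williamson benzylation of the only free phenol masks O6 before the strongly basic step and gives two benzyl ethers that can be removed together at the end.

Step 10
Reactants: 24 hexanoyl chloride
Product: 25 N-methoxy-N-methylhexanamide
Conditions: MeNH(OMe)·HCl, K2CO3, EtOAc/H2O, 0 °C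
Reagents that add atoms: N,O-dimethylhydroxylamine hydrochloride (CNOC.Cl)
Why: Schotten–Baumann acylation of N,O-dimethylhydroxylamine gives the Weinreb amide, an acyl donor that stops cleanly at the ketone stage.

Step 11
Reactants: 23 tert-butyl 4-(benzyloxy)-2-[2-(benzyloxy)-4-methoxy-6-pentylphenoxy]-6-methylbenzoate; 25 N-methoxy-N-methylhexanamide
Product: 28 tert-butyl 4-(benzyloxy)-2-[2-(benzyloxy)-4-methoxy-6-pentylphenoxy]-6-(2-oxoheptyl)benzoate, via benzylic organolithium 26 (not isolated), via lithium hemiaminal alkoxide 27 (not isolated)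
Conditions: LiN(i-Pr)2 (1.2 equiv), THF, −78 °C; then 25, −78 to −20 °C; then AcOH
Reagents that add atoms: none
Why: The methyl group ortho to the ester is the most acidic C–H (lateral lithiation of an o-toluate), the tert-butyl ester suppresses self-condensation, and the Weinreb amide holds the product as chelated adduct 27 so that the acidic keto ester appears only on quenching.

Step 12
Reactants: 28 tert-butyl 4-(benzyloxy)-2-[2-(benzyloxy)-4-methoxy-6-pentylphenoxy]-6-(2-oxoheptyl)benzoate
Product: 30 6-(benzyloxy)-8-[2-(benzyloxy)-4-methoxy-6-pentylphenoxy]-3-pentyl-1H-isochromen-1-one, via keto acid 29 (not isolated)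
Conditions: 20% CF3CO2H in CH2Cl2, 0 °C to rt
Reagents that add atoms: none
Why: Acidolysis of the tert-butyl ester by alkyl–oxygen cleavage does not depend on access to the hindered acyl carbon, and the freed 2-(2-oxoalkyl)benzoic acid should cyclodehydrate under the same acid to the 3-alkylisocoumarin (enol lactonisation), while aryl benzyl ethers tolerate dilute acid for the short time needed.

Step 13
Reactants: 30 6-(benzyloxy)-8-[2-(benzyloxy)-4-methoxy-6-pentylphenoxy]-3-pentyl-1H-isochromen-1-one
Product: 31 6-hydroxy-8-(2-hydroxy-4-methoxy-6-pentylphenoxy)-3-pentyl-1H-isochromen-1-one (Compound NP-007099)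
Conditions: BCl3 (4 equiv), C6HMe5 (6 equiv), CH2Cl2, −78 °C; then H2O
Reagents that add atoms: none
Why: BCl3 with pentamethylbenzene as cation scavenger cleaves aryl benzyl ethers at −78 °C and should leave the aryl methyl ether, the diaryl ether, the lactone and the C3–C4 double bond intact, the last of which hydrogenolysis could reduce.

**Compound list**

1 | olivetol (5-pentylbenzene-1,3-diol) | CCCCCc1cc(O)cc(O)c1 | starting material
2 | [(2,4-dihydroxy-6-pentylphenyl)methylidene]dimethylammonium chloride | C[N+](C)=Cc1c(O)cc(O)cc1CCCCC.[Cl-] | intermediate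
3 | 2,4-dihydroxy-6-pentylbenzaldehyde | O=Cc1c(O)cc(O)cc1CCCCC | intermediate
4 | 2-hydroxy-4-methoxy-6-pentylbenzaldehyde | O=Cc1c(O)cc(OC)cc1CCCCC | intermediate
5 | 2-(benzyloxy)-4-methoxy-6-pentylbenzaldehyde | O=Cc1c(OCc2ccccc2)cc(OC)cc1CCCCC | intermediate
6 | 2-(benzyloxy)-4-methoxy-6-pentylphenyl formate | O=COc1c(OCc2ccccc2)cc(OC)cc1CCCCC | intermediate
7 | 2-(benzyloxy)-4-methoxy-6-pentylphenol | Oc1c(OCc2ccccc2)cc(OC)cc1CCCCC | intermediate
8 | trichloroethylene | ClC=C(Cl)Cl | starting material
9 | dichloroacetylene | ClC#CCl | intermediate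
10 | 1-(benzyloxy)-2-{[(E)-1,2-dichloroethenyl]oxy}-5-methoxy-3-pentylbenzene | Cl/C=C(/Cl)Oc1c(OCc2ccccc2)cc(OC)cc1CCCCC | intermediate
11 | 1-(benzyloxy)-2-[(chloroethynyl)oxy]-5-methoxy-3-pentylbenzene | ClC#COc1c(OCc2ccccc2)cc(OC)cc1CCCCC | intermediate
12 | lithium [2-(benzyloxy)-4-methoxy-6-pentylphenoxy]acetylide | [Li]C#COc1c(OCc2ccccc2)cc(OC)cc1CCCCC | intermediate
13 | 1-(benzyloxy)-2-(ethynyloxy)-5-methoxy-3-pentylbenzene | C#COc1c(OCc2ccccc2)cc(OC)cc1CCCCC | intermediate
14 | tert-butyl diazoacetate | CC(C)(C)OC(=O)C=[N+]=[N-] | starting material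
15 | methacrolein (2-methylprop-2-enal) | C=C(C)C=O | starting material
16 | tert-butyl 2-diazo-3-hydroxy-4-methylpent-4-enoate (racemic) | CC(C)(C)OC(=O)C(=[N+]=[N-])C(O)C(C)=C | intermediate
17 | tert-butyl 2-diazo-4-methyl-3-oxopent-4-enoate | CC(C)(C)OC(=O)C(=[N+]=[N-])C(=O)C(C)=C | intermediate
18 | tert-butyl 3-methyl-2-(oxomethylidene)but-3-enoate | CC(C)(C)OC(=O)C(=C=O)C(C)=C | intermediate
19 | tert-butyl 2-[2-(benzyloxy)-4-methoxy-6-pentylphenoxy]-4-oxo-1-(prop-1-en-2-yl)cyclobut-2-ene-1-carboxylate (racemic) | CC(C)(C)OC(=O)C1(C(C)=C)C(=O)C=C1Oc1c(OCc2ccccc2)cc(OC)cc1CCCCC | intermediate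
20 | tert-butyl (2Z)-3-[2-(benzyloxy)-4-methoxy-6-pentylphenoxy]-5-oxo-2-(prop-1-en-2-yl)penta-2,4-dienoate | O=C=C/C(Oc1c(OCc2ccccc2)cc(OC)cc1CCCCC)=C(\C(C)=C)C(=O)OC(C)(C)C | intermediate
21 | tert-butyl 6-[2-(benzyloxy)-4-methoxy-6-pentylphenoxy]-2-methyl-4-oxocyclohexa-1,5-diene-1-carboxylate | CC(C)(C)OC(=O)C1=C(C)CC(=O)C=C1Oc1c(OCc2ccccc2)cc(OC)cc1CCCCC | intermediate
22 | tert-butyl 2-[2-(benzyloxy)-4-methoxy-6-pentylphenoxy]-4-hydroxy-6-methylbenzoate | CC(C)(C)OC(=O)c1c(C)cc(O)cc1Oc1c(OCc2ccccc2)cc(OC)cc1CCCCC | intermediate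
23 | tert-butyl 4-(benzyloxy)-2-[2-(benzyloxy)-4-methoxy-6-pentylphenoxy]-6-methylbenzoate | CC(C)(C)OC(=O)c1c(C)cc(OCc2ccccc2)cc1Oc1c(OCc2ccccc2)cc(OC)cc1CCCCC | intermediate
24 | hexanoyl chloride | CCCCCC(=O)Cl | starting material
25 | N-methoxy-N-methylhexanamide | CCCCCC(=O)N(C)OC | intermediate
26 | tert-butyl 4-(benzyloxy)-2-[2-(benzyloxy)-4-methoxy-6-pentylphenoxy]-6-(lithiomethyl)benzoate | CC(C)(C)OC(=O)c1c(C[Li])cc(OCc2ccccc2)cc1Oc1c(OCc2ccccc2)cc(OC)cc1CCCCC | intermediate
27 | lithium 1-{5-(benzyloxy)-3-[2-(benzyloxy)-4-methoxy-6-pentylphenoxy]-2-(tert-butoxycarbonyl)phenyl}-2-[methoxy(methyl)amino]heptan-2-olate | CCCCCC(O[Li])(Cc1cc(OCc2ccccc2)cc(Oc2c(OCc3ccccc3)cc(OC)cc2CCCCC)c1C(=O)OC(C)(C)C)N(C)OC | intermediate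
28 | tert-butyl 4-(benzyloxy)-2-[2-(benzyloxy)-4-methoxy-6-pentylphenoxy]-6-(2-oxoheptyl)benzoate | CCCCCC(=O)Cc1cc(OCc2ccccc2)cc(Oc2c(OCc3ccccc3)cc(OC)cc2CCCCC)c1C(=O)OC(C)(C)C | intermediate
29 | 4-(benzyloxy)-2-[2-(benzyloxy)-4-methoxy-6-pentylphenoxy]-6-(2-oxoheptyl)benzoic acid | CCCCCC(=O)Cc1cc(OCc2ccccc2)cc(Oc2c(OCc3ccccc3)cc(OC)cc2CCCCC)c1C(=O)O | intermediate
30 | 6-(benzyloxy)-8-[2-(benzyloxy)-4-methoxy-6-pentylphenoxy]-3-pentyl-1H-isochromen-1-one | CCCCCc1cc2cc(OCc3ccccc3)cc(Oc3c(OCc4ccccc4)cc(OC)cc3CCCCC)c2c(=O)o1 | intermediate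
31 | 6-hydroxy-8-(2-hydroxy-4-methoxy-6-pentylphenoxy)-3-pentyl-1H-isochromen-1-one (Compound NP-007099) | CCCCCc1cc2cc(O)cc(Oc3c(O)cc(OC)cc3CCCCC)c2c(=O)o1 | target

**Step count**

Total: 13 steps. Longest linear sequence: 11 steps (olivetol 1 to target 31 through steps 1–6, 8, 9, 11, 12 and 13); steps 7 and 10 are one-step side branches.

**Steps most likely to fail, with fallbacks**

Step 8. The acyl-type ketene may be captured through its ester carbonyl in a hetero (4+2) mode, the alkoxy group may migrate in the Wolff step instead of the isopropenyl group, or the product phenol may be acylated by surplus ketene. The fallback forms the C8–O bond by known palladium-catalysed aryl ether coupling; it sets out from phenol 7 and returns at 30. Commercial ethyl orsellinate (ethyl 2,4-dihydroxy-6-methylbenzoate) F1 would be benzylated at its non-chelated 4-hydroxyl (BnBr, K2CO3, acetone) to ethyl 4-(benzyloxy)-2-hydroxy-6-methylbenzoate F2. Treatment with (CF3SO2)2O and pyridine would give ethyl 4-(benzyloxy)-6-methyl-2-{[(trifluoromethyl)sulfonyl]oxy}benzoate F3. Buchwald–Hartwig etherification of F3 with 7 (Pd(OAc)2, 2-(di-tert-butylphosphino)-2',4',6'-triisopropylbiphenyl, K3PO4, toluene, 100 °C) should give ethyl 4-(benzyloxy)-2-[2-(benzyloxy)-4-methoxy-6-pentylphenoxy]-6-methylbenzoate F4. Lateral lithiation and acylation with 25 as in step 11 would give ethyl 4-(benzyloxy)-2-[2-(benzyloxy)-4-methoxy-6-pentylphenoxy]-6-(2-oxoheptyl)benzoate F5. Acid-catalysed enol lactonisation (p-TsOH, toluene, reflux, loss of ethanol) then returns to the route at 30.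

Step 6. n-BuLi may metalate the benzylic position of the benzyl ether, and the terminal ynol ether may oligomerise or hydrate while it is concentrated or chromatographed. The fallback sets out from 10 and returns at 13. The acetylide 12 generated from 10 would be captured with Me3SiCl instead of a proton to give {[2-(benzyloxy)-4-methoxy-6-pentylphenoxy]ethynyl}trimethylsilane F6, a silyl-capped ynol ether that can be purified and stored. Desilylation with catalytic K2CO3 in MeOH immediately before step 8 would release 13 in solution, which is used without isolation.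

Step 12. Acid may strip the benzyl groups with C-benzylation or tert-butylation of the electron-rich rings, or the closure may stall at the hydroxy lactone stage. The fallback reverses the order of deprotection and ring closure; it sets out from 28 and returns at 31. Hydrogenolysis of 28 (H2, Pd/C, EtOAc, rt), which at this stage has no reducible alkene, would give tert-butyl 4-hydroxy-2-(2-hydroxy-4-methoxy-6-pentylphenoxy)-6-(2-oxoheptyl)benzoate F7. Treatment of F7 with CF3CO2H in CH2Cl2 would cleave the ester and close the lactone directly to 31, bypassing 30 and step 13.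

**Further compounds**

F1 | step 8 | ethyl orsellinate (ethyl 2,4-dihydroxy-6-methylbenzoate) | CCOC(=O)c1c(C)cc(O)cc1O
F2 | step 8 | ethyl 4-(benzyloxy)-2-hydroxy-6-methylbenzoate | CCOC(=O)c1c(C)cc(OCc2ccccc2)cc1O
F3 | step 8 | ethyl 4-(benzyloxy)-6-methyl-2-{[(trifluoromethyl)sulfonyl]oxy}benzoate | CCOC(=O)c1c(C)cc(OCc2ccccc2)cc1OS(=O)(=O)C(F)(F)F
F4 | step 8 | ethyl 4-(benzyloxy)-2-[2-(benzyloxy)-4-methoxy-6-pentylphenoxy]-6-methylbenzoate | CCOC(=O)c1c(C)cc(OCc2ccccc2)cc1Oc1c(OCc2ccccc2)cc(OC)cc1CCCCC
F5 | step 8 | ethyl 4-(benzyloxy)-2-[2-(benzyloxy)-4-methoxy-6-pentylphenoxy]-6-(2-oxoheptyl)benzoate | CCCCCC(=O)Cc1cc(OCc2ccccc2)cc(Oc2c(OCc3ccccc3)cc(OC)cc2CCCCC)c1C(=O)OCC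
F6 | step 6 | {[2-(benzyloxy)-4-methoxy-6-pentylphenoxy]ethynyl}trimethylsilane | C[Si](C)(C)C#COc1c(OCc2ccccc2)cc(OC)cc1CCCCC
F7 | step 12 | tert-butyl 4-hydroxy-2-(2-hydroxy-4-methoxy-6-pentylphenoxy)-6-(2-oxoheptyl)benzoate | CCCCCC(=O)Cc1cc(O)cc(Oc2c(O)cc(OC)cc2CCCCC)c1C(=O)OC(C)(C)C
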